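In a one-step world D→X a single constant draws the curve. But in the amber and red runs J rose first and X lagged, so I reckoned with two steps (consecutive reactions, J the intermediate), and took Q and G as amounts read from the runs.

| flask | D | temperature | remark | time |
|---|---|---|---|---|
| amber | 1.4 M | 57 °C | run made earlier |  |
| red | 2.2 M | 72 °C | run made earlier |  |
| ash | 1.0 M | 60 °C |  | 3.0 h |
| birch | 1.0 M | 68 °C |  | 3.0 h |

amber run (percent of the D charged)

| time / h | D / % | G / % | J / % | Q / % | X / % |
|---|---|---|---|---|---|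
| 0.500 | 79 | 1 | 12 | 10 | 1 |
| 1.00 | 62 | 0 | 20 | 16 | 4 |
| 1.33 | 54 | 1 | 23 | 14 | 4 |
| 2.00 | 42 | 4 | 30 | 15 | 9 |
| 2.50 | 40 | 3 | 33 | 16 | 14 |

red run (percent of the D charged)

| time / min | D / % | G / % | J / % | Q / % | X / % |
|---|---|---|---|---|---|
| 6.00 | 82 | 1 | 14 | 6 | 2 |
| 20.0 | 55 | 1 | 27 | 10 | 5 |
| 30.0 | 47 | 3 | 35 | 5 | 7 |
| 50.0 | 28 | 3 | 42 | 7 | 24 |
| 80.0 | 17 | 3 | 34 | 2 | 43 |

(readings scatter by 1.5 percentage points)

- which of these there is most of at the end, counted by the D in it, ash (X / J / D / Q / G)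
- which of these there is most of at the end, counted by the D in it, birch (X / J / D / Q / G)
- how much there is at the end of the one of these that leads, in percent of the D charged: ash
- how much there is at the end of the one of these that leads, in percent of the D charged: birch

- I wrote a for the constant of D→J, b for J→X, and c for the apparent decay of D, ln(1/D)/t. Up to the last readings, a = (J+X)/∫D dt, so a was 0.310 h⁻¹ in amber and 1.34 h⁻¹ in red.
- From b = X/∫J dt, b read 0.271 h⁻¹ and 1.01 h⁻¹, and c read 0.367 h⁻¹ and 1.33 h⁻¹.
- Ash lies 0.200 of the way from amber to red, so in logarithms a was 0.415 h⁻¹, b 0.353 h⁻¹ and c 0.474 h⁻¹.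
- J is made at aD and used at bJ, so I took the hand-over ratio κ = a/b, here 1.18, and M = κD/J. In my two steps J rises while M exceeds 1 and falls once M is below 1.
- My ash curve started with slope a, bent over, and crossed M = 1 at 2.44 h at 37.1% J. It then sank towards zero, passing 36.2% at the asked time.
- Taking Q and G from amber's last reading, my ash reckoning held D 24.1% and X 20.7%, so J stood higher than either.
- Birch lies 0.733 of the way, giving a 0.908 h⁻¹, b 0.712 h⁻¹ and c 0.943 h⁻¹. My birch curve crossed at 1.22 h, leaving J 23.2% and D 5.91%. With Q and G from red's last reading, X was 65.9%, higher than either.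
- The forecast said J at 36% in ash and X at 62% in birch, reasoning that “J builds first and X follows with a lag”. The flasks gave J at 33.8% in ash and X at 63.2% in birch.

    Q ⇌ G (K = 1.30, k = 4.30 × 10⁻⁵ s⁻¹, Ea = 104 kJ mol⁻¹, ΔH = 2.00 kJ mol⁻¹)
    J → X (k = 9.00 × 10⁻⁵ s⁻¹, Ea = 93.0 kJ mol⁻¹)
    D ⇌ Q (K = 0.360, k = 9.00 × 10⁻⁵ s⁻¹, Ea = 108 kJ mol⁻¹, ΔH = −74.0 kJ mol⁻¹)
    D → J (k = 1.10 × 10⁻⁴ s⁻¹, Ea = 99.0 kJ mol⁻¹)
    (constants at 60 °C)

- With the D and J found in ash at the end, M was 0.883, below 1, so by κ ash stood just past its crossing. The main reason for the gap in J between ash and birch was the difference in temperature: J stood at 23.4% in birch, against 33.8% without that difference.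
- For the same flask as ash read earlier, at 2.0 h, κ and my curve gave M = 1.26, so by my curve J was still rising there. That flask held 32.7% J, against 33.8% in ash at the asked time.

The runs are calculated from invented constants; scatter was added.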